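**Retrosynthetic overview**
1. Labels: the target is a 3,7-dioxabicyclo[3.3.0]octane. Ring A = C1(OH)–C2H(Ar)–O3–C4H2–C5H, ring B = C5–C6H(Ar)–O7–C8H2–C1, Ar = 3,4-dimethoxyphenyl. The C2 aryl is exo and the C6 aryl is endo.
2. Ring A is closed last, through the O3–C4 bond by a 5-exo-tet displacement. C1–OH and C2–O are set together by syn-dihydroxylation of a (Z)-C1=C2 benzylidene group on ring B.
3. Ring B is made first. A new cobalt-hydride hydroboration/cyclization of a 1,6-enyne forms the C1–C5 bond, the C5 stereocentre, the (Z)-alkene and the C4–B bond in one step.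
4. The enyne comes from the O7–C8 bond: Williamson coupling of (R)-1-arylallyl alcohol (C6 set by lipase resolution) with 3-arylpropargyl bromide.
5. Building blocks: 3,4-dimethoxybenzaldehyde + vinylmagnesium bromide, and 4-iodo-1,2-dimethoxybenzene + propargyl alcohol.

Assumption: the face preference of the Co(acac)2/Ph-BPE catalyst on this untested substrate class cannot be known in advance, so the ligand is used as whichever commercial antipode gives insertion on the Re face of the vinyl CH.

**Step 1**
Reactants: 1 4-iodo-1,2-dimethoxybenzene; 2 prop-2-yn-1-ol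
Product: 3 3-(3,4-dimethoxyphenyl)prop-2-yn-1-ol
Conditions: PdCl2(PPh3)2 (2 mol %), CuI (4 mol %), Et3N/THF 1:1, rt
Reagents that add atoms: none
Why: Sonogashira coupling of an aryl iodide with a terminal alkyne runs at room temperature even on this electron-rich ring, tolerates the free hydroxyl group and forms no stereocentre.

**Step 2**
Reactants: 3 3-(3,4-dimethoxyphenyl)prop-2-yn-1-ol
Product: 4 4-(3-bromoprop-1-yn-1-yl)-1,2-dimethoxybenzene
Conditions: PBr3 (0.4 equiv), pyridine (5 mol %), Et2O, 0 °C
Reagents that add atoms: phosphorus tribromide, BrP(Br)Br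
Why: PBr3 bromination of a primary propargylic alcohol is an SN2 displacement of its phosphite ester and leaves the alkyne and the aryl methyl ethers untouched.

**Step 3**
Reactants: 5 3,4-dimethoxybenzaldehyde; 6 vinylmagnesium bromide
Product: 8 rac-1-(3,4-dimethoxyphenyl)prop-2-en-1-ol, via bromomagnesium alkoxide 7 (not isolated)
Conditions: THF, 0 °C; then sat. aq. NH4Cl
Reagents that add atoms: none
Why: Grignard 1,2-addition to a non-enolisable aromatic aldehyde gives the racemic allylic alcohol cleanly, and the C6 configuration is sorted out in step 4.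

**Step 4**
Reactants: 8 rac-1-(3,4-dimethoxyphenyl)prop-2-en-1-ol
Product: 9 (1R)-1-(3,4-dimethoxyphenyl)prop-2-en-1-yl acetate
Conditions: immobilised Candida antarctica lipase B, vinyl acetate (2 equiv), MTBE, 30 °C, stopped at 50 % conversion; chromatography on Et3N-washed silica
Reagents that add atoms: vinyl acetate, C=COC(C)=O
Why: Lipase-catalysed kinetic resolution by irreversible transesterification acylates only the enantiomer that fits the Kazlauskas rule (aryl large, vinyl medium), which is (R), so C6 is obtained in the configuration of the target.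

**Step 5**
Reactants: 9 (1R)-1-(3,4-dimethoxyphenyl)prop-2-en-1-yl acetate
Product: 10 (1R)-1-(3,4-dimethoxyphenyl)prop-2-en-1-ol
Conditions: K2CO3 (0.2 equiv), MeOH, 0 °C, 30 min
Reagents that add atoms: none
Why: Base-catalysed transesterification (Zemplén-type methanolysis) breaks the acyl–oxygen bond and not the C6–O bond, so the configuration is retained.

**Step 6**
Reactants: 10 (1R)-1-(3,4-dimethoxyphenyl)prop-2-en-1-ol; 4 4-(3-bromoprop-1-yn-1-yl)-1,2-dimethoxybenzene
Product: 12 4-[(1R)-1-{[3-(3,4-dimethoxyphenyl)prop-2-yn-1-yl]oxy}prop-2-en-1-yl]-1,2-dimethoxybenzene, via sodium alkoxide 11 (not isolated)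
Conditions: NaH (1.2 equiv), THF/DMF 4:1, 0 °C; then 4 (1.1 equiv), 0 °C to rt
Reagents that add atoms: none
Why: In this Williamson ether synthesis the alkoxide attacks the primary propargylic bromide by SN2, the C6–O bond is never broken and the (R) configuration passes into 12.

**Step 7**
Reactants: 12 4-[(1R)-1-{[3-(3,4-dimethoxyphenyl)prop-2-yn-1-yl]oxy}prop-2-en-1-yl]-1,2-dimethoxybenzene
Product: 13 2-{[(2R,3S,4Z)-2-(3,4-dimethoxyphenyl)-4-[(3,4-dimethoxyphenyl)methylidene]oxolan-3-yl]methyl}-4,4,5,5-tetramethyl-1,3,2-dioxaborolane (aryl and CH2B groups cis)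
Conditions: Co(acac)2 (5 mol %), Ph-BPE [1,2-bis(trans-2,5-diphenylphospholano)ethane] (6 mol %, the antipode that furnishes 3S), HBpin (1.3 equiv, added over 1 h), toluene, 25 °C
Reagents that add atoms: pinacolborane, CC1(C)OBOC1(C)C
Why: Proposed new method: a low-valent cobalt hydride formed from Co(acac)2, the bisphosphine and HBpin adds syn across the aryl alkyne with cobalt on the carbon next to the tether (this fixes the (Z)-alkene, H2 cis to C5); the alkenyl-cobalt then inserts the chelated vinyl group 5-exo (C1–C5 bond, ring B), and sigma-bond metathesis of the primary alkyl-cobalt with HBpin releases 13 and the hydride; the insertion face (Re face of the vinyl CH, giving 3S) is dictated by the C2-symmetric ligand pocket, worth about 2–3 kcal/mol on achiral enynes, which must override the roughly 1 kcal/mol substrate preference for a pseudo-equatorial aryl group and so force the contra-steric 2,3-cis oxolane needed for the endo C6 aryl; the closest known reaction type is the enantioselective cobalt-catalysed hydroboration/cyclization of achiral 1,6-enynes, which has not been shown on an enyne with a stereocentre at the allylic ether carbon nor used for catalyst-over-substrate diastereocontrol.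

**Step 8**
Reactants: 13 the cis boronate from step 7
Product: 14 [(2R,3R,4Z)-2-(3,4-dimethoxyphenyl)-4-[(3,4-dimethoxyphenyl)methylidene]oxolan-3-yl]methanol
Conditions: H2O2 (30 %), NaOH (3 M), THF, 0 °C
Reagents that add atoms: hydrogen peroxide, OO
Why: Standard boronate oxidation by 1,2-migration of the primary carbon from boron to peroxide oxygen changes no stereocentre (the descriptor changes only by priority) and does not touch the unactivated styrene-type alkene.

**Step 9**
Reactants: 14 [(2R,3R,4Z)-2-(3,4-dimethoxyphenyl)-4-[(3,4-dimethoxyphenyl)methylidene]oxolan-3-yl]methanol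
Product: 15 [(2R,3R,4Z)-2-(3,4-dimethoxyphenyl)-4-[(3,4-dimethoxyphenyl)methylidene]oxolan-3-yl]methyl 4-methylbenzenesulfonate
Conditions: TsCl (1.2 equiv), Et3N (2 equiv), DMAP (5 mol %), CH2Cl2, 0 °C
Reagents that add atoms: 4-toluenesulfonyl chloride, Cc1ccc(cc1)S(=O)(=O)Cl
Why: Tosylation of the only hydroxyl group makes C4 an electrophile under cold basic conditions that spare the acid-sensitive benzylic ether and the alkene.

**Step 10**
Reactants: 15 the tosylate from step 9
Product: 17 (+)-gmelinol, via diol tosylate 16 (not isolated)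
Conditions: OsO4 (2 mol %), NMO (1.3 equiv), acetone/H2O 4:1, 0 °C to rt; then K2CO3 (2 equiv), MeOH, 40 °C
Reagents that add atoms: N-methylmorpholine N-oxide, C[N+]1([O-])CCOCC1; water, O (both oxygens are passed on through the catalytic OsO4)
Why: Upjohn dihydroxylation adds both oxygens suprafacially to the (Z)-alkene from the ring face opposite the cis-disposed C5 side chain and C6 aryl group, which sets C1 as (S) and C2 as (R), and the C2 alkoxide then closes ring A by a 5-exo-tet Williamson displacement at C4 with retention at C2 (exo aryl), while the tertiary C1 hydroxyl is trans to C4 on ring B and cannot compete.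

**Compound list**
1 | 4-iodo-1,2-dimethoxybenzene | Ic1ccc(OC)c(OC)c1 | starting material
2 | prop-2-yn-1-ol | C#CCO | starting material
3 | 3-(3,4-dimethoxyphenyl)prop-2-yn-1-ol | COc1ccc(C#CCO)cc1OC | intermediate
4 | 4-(3-bromoprop-1-yn-1-yl)-1,2-dimethoxybenzene | COc1ccc(C#CCBr)cc1OC | intermediate
5 | 3,4-dimethoxybenzaldehyde | COc1ccc(C=O)cc1OC | starting material
6 | vinylmagnesium bromide | C=C[Mg]Br | starting material
7 | bromomagnesium 1-(3,4-dimethoxyphenyl)prop-2-en-1-olate (racemic) | C=CC(O[Mg]Br)c1ccc(OC)c(OC)c1 | intermediate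
8 | rac-1-(3,4-dimethoxyphenyl)prop-2-en-1-ol | C=CC(O)c1ccc(OC)c(OC)c1 | intermediate
9 | (1R)-1-(3,4-dimethoxyphenyl)prop-2-en-1-yl acetate | C=C[C@@H](OC(C)=O)c1ccc(OC)c(OC)c1 | intermediate
10 | (1R)-1-(3,4-dimethoxyphenyl)prop-2-en-1-ol | C=C[C@@H](O)c1ccc(OC)c(OC)c1 | intermediate
11 | sodium (1R)-1-(3,4-dimethoxyphenyl)prop-2-en-1-olate | [Na+].C=C[C@@H]([O-])c1ccc(OC)c(OC)c1 | intermediate
12 | 4-[(1R)-1-{[3-(3,4-dimethoxyphenyl)prop-2-yn-1-yl]oxy}prop-2-en-1-yl]-1,2-dimethoxybenzene | C=C[C@@H](OCC#Cc1ccc(OC)c(OC)c1)c1ccc(OC)c(OC)c1 | intermediate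
13 | 2-{[(2R,3S,4Z)-2-(3,4-dimethoxyphenyl)-4-[(3,4-dimethoxyphenyl)methylidene]oxolan-3-yl]methyl}-4,4,5,5-tetramethyl-1,3,2-dioxaborolane | CC1(C)OB(C[C@@H]2[C@H](c3ccc(OC)c(OC)c3)OC/C2=C\c4ccc(OC)c(OC)c4)OC1(C)C | intermediate
14 | [(2R,3R,4Z)-2-(3,4-dimethoxyphenyl)-4-[(3,4-dimethoxyphenyl)methylidene]oxolan-3-yl]methanol | OC[C@@H]1[C@H](c2ccc(OC)c(OC)c2)OC/C1=C\c3ccc(OC)c(OC)c3 | intermediate
15 | [(2R,3R,4Z)-2-(3,4-dimethoxyphenyl)-4-[(3,4-dimethoxyphenyl)methylidene]oxolan-3-yl]methyl 4-methylbenzenesulfonate | Cc1ccc(cc1)S(=O)(=O)OC[C@@H]2[C@H](c3ccc(OC)c(OC)c3)OC/C2=C\c4ccc(OC)c(OC)c4 | intermediate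
16 | [(2R,3R,4S)-2-(3,4-dimethoxyphenyl)-4-[(R)-(3,4-dimethoxyphenyl)(hydroxy)methyl]-4-hydroxyoxolan-3-yl]methyl 4-methylbenzenesulfonate | Cc1ccc(cc1)S(=O)(=O)OC[C@@H]2[C@H](c3ccc(OC)c(OC)c3)OC[C@]2(O)[C@H](O)c4ccc(OC)c(OC)c4 | intermediate
17 | (+)-gmelinol, (1S,2R,5R,6R)-2,6-bis(3,4-dimethoxyphenyl)-3,7-dioxabicyclo[3.3.0]octan-1-ol | COc1ccc([C@H]2OC[C@@H]3[C@H](c4ccc(OC)c(OC)c4)OC[C@]23O)cc1OC | target

**Step count**
Total: 10 steps. Longest linear sequence: 8 steps (steps 3 to 10, from 3,4-dimethoxybenzaldehyde).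

**Three steps most likely to fail**

1. Step 7 (the proposed new step). The substrate bias for the 2,3-trans ring may beat the ligand. The cobalt hydride may also hydroborate the vinyl group directly, or cleave the allylic ether after Markovnikov insertion. The fallback uses known chemistry, sets out from 12 and comes back at 14. A palladium-hydride enyne cycloisomerization (Pd(OAc)2 5 mol %, PPh3 10 mol %, toluene, 60 °C) proceeds by syn hydropalladation of the alkyne, 5-exo carbopalladation and beta-hydride loss of H5. It gives the cross-conjugated diene (2S,4Z)-2-(3,4-dimethoxyphenyl)-4-[(3,4-dimethoxyphenyl)methylidene]-3-methylideneoxolane F1, in which C5 is trigonal. The diene is used without storage. 9-BBN (1.1 equiv, THF, 0 °C) adds to the 1,1-disubstituted methylidene group from the face away from the C6 aryl group. This gives 9-{[(2R,3S,4Z)-2-(3,4-dimethoxyphenyl)-4-[(3,4-dimethoxyphenyl)methylidene]oxolan-3-yl]methyl}-9-borabicyclo[3.3.1]nonane F2, so H5 enters trans to the aryl group and C4 ends cis to it by simple steric approach control. H2O2/NaOH then gives 14, and 13 is bypassed.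

2. Step 10. The homoallylic tosylate may ionise in aqueous acetone with participation of the electron-rich styrene. Hydrolysis of the hindered osmate may also be slow. The fallback sets out from 14 and comes back at 17. It reverses the order of events and changes the activation. Upjohn dihydroxylation of the free alcohol 14 gives (2R,3R,4S)-2-(3,4-dimethoxyphenyl)-4-[(R)-(3,4-dimethoxyphenyl)(hydroxy)methyl]-3-(hydroxymethyl)oxolan-4-ol F3, which is isolated. A Mitsunobu cyclodehydration (PPh3, DIAD, THF, 0 °C) then activates the least hindered primary C4 hydroxyl as its oxyphosphonium salt, and the C2 hydroxyl displaces it with retention at C2. No sulfonate passes through an aqueous oxidation, and 15 and 16 are bypassed.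

3. Step 4. Acetate 9 is a doubly activated (benzylic, allylic, para-alkoxy) ester. It may racemise or transpose to the cinnamyl isomer during isolation, and half of the material is lost in any case. The fallback sets out from 8 and comes back at 10. It replaces resolution by asymmetric reduction. MnO2 (CH2Cl2, rt) oxidises 8 to 1-(3,4-dimethoxyphenyl)prop-2-en-1-one F4. Corey–Bakshi–Shibata reduction ((S)-Me-CBS 10 mol %, catecholborane, toluene, −78 °C), with the aryl group as the large substituent, then gives (R)-10 directly, and 9 is bypassed.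

**Further compounds**
F1 | step 7 | (2S,4Z)-2-(3,4-dimethoxyphenyl)-4-[(3,4-dimethoxyphenyl)methylidene]-3-methylideneoxolane | C=C1[C@H](c2ccc(OC)c(OC)c2)OC/C1=C\c3ccc(OC)c(OC)c3
F2 | step 7 | 9-{[(2R,3S,4Z)-2-(3,4-dimethoxyphenyl)-4-[(3,4-dimethoxyphenyl)methylidene]oxolan-3-yl]methyl}-9-borabicyclo[3.3.1]nonane | C1CC2CCCC(C1)B2C[C@@H]3[C@H](c4ccc(OC)c(OC)c4)OC/C3=C\c5ccc(OC)c(OC)c5
F3 | step 10 | (2R,3R,4S)-2-(3,4-dimethoxyphenyl)-4-[(R)-(3,4-dimethoxyphenyl)(hydroxy)methyl]-3-(hydroxymethyl)oxolan-4-ol | OC[C@@H]1[C@H](c2ccc(OC)c(OC)c2)OC[C@]1(O)[C@H](O)c3ccc(OC)c(OC)c3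
F4 | step 4 | 1-(3,4-dimethoxyphenyl)prop-2-en-1-one | C=CC(=O)c1ccc(OC)c(OC)c1
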